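(The runs were computed for an exercise; the scatter is artificial.)

D came late in the runs I had: the ochre run read 7% of it after 8.00 min, beside 25% of J, and the cold red run read 1% after 60.0 min. So the amount of J in a short run looked like a matter of how much G reached Z.

| setting | red | ochre | grey | winter | autumn | noon | dawn |
|---|---|---|---|---|---|---|---|
| Z | 10 mM | 10 mM | 20 mM | 10 mM | 10 mM | 10 mM | 10 mM |
| Q | 11 mM | 11 mM | 11 mM | 11.0 mM | 11.0 mM | 11.0 mM | 11.0 mM |
| G | 6 mM | 9 mM | 12 mM | 12.0 mM | 12.0 mM | 12.0 mM | 12.0 mM |
| X | 2 mM | 2 mM | 2 mM | 2.00 mM | 2.00 mM | 2.00 mM | 2.00 mM |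
| temperature | −30 °C | 12 °C | −30 °C | 25 °C | −25 °C | 50 °C | 0 °C |
| remark | run made earlier | run made earlier | run made earlier |  |  |  |  |
| time |  |  |  | 3.0 min | 3.0 min | 3.0 min | 3.0 min |

| run | time / min | J / % | D / % |
|---|---|---|---|
| red | 10.0 | 1 | 0 |
| red | 20.0 | 2 | 1 |
| red | 30.0 | 6 | 0 |
| red | 40.0 | 8 | 1 |
| red | 50.0 | 10 | 0 |
| red | 60.0 | 10 | 1 |
| ochre | 1.33 | 9 | 0 |
| ochre | 2.50 | 12 | 0 |
| ochre | 4.00 | 16 | 0 |
| ochre | 5.00 | 19 | 3 |
| ochre | 6.00 | 22 | 1 |
| ochre | 8.00 | 25 | 7 |
| grey | 5.00 | 5 | 1 |
| grey | 12.0 | 5 | 3 |
| grey | 25.0 | 10 | 0 |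
| grey | 40.0 | 14 | 0 |
| grey | 60.0 | 19 | 2 |

(each reading ± 2 percentage points)

- the numbers in the tables scatter by 2 percentage points (one standard deviation)

- the flask with the highest amount of J, in percent of the Z charged ("all alike" if they lie within 1.5 percentage points) (winter / autumn / noon / dawn / all alike)
- final J, as a percentage of the Z charged, in winter
- final J, as a percentage of the Z charged, in autumn
- final J, as a percentage of the Z charged, in noon
- final J, as a percentage of the Z charged, in dawn

The ochre run read 9% of J at 1.33 min but 25% at 8.00 min, a rate that dropped early even allowing for the scatter. I therefore supposed that G + X was a fast step, finished at once, and reckoned with the G it leaves free.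

That gave me two limits. In the cold limit J grows on a straight line with no D: the red run's 10% in 60.0 min, scaled for G from 6 mM to 12.0 mM and cut to 3.0 min, gave 1.00% at −30 °C, so I expected autumn, at −25 °C, a little above that. In the hot limit I took G as the limiting reagent and let Z and Q share c(G) − c(X) in proportion to their charges, as if the two were equally fast, with the whole of it used; the Z converted, J and D together, then comes to the free-G share, (c(G) − c(X))/(c(Z) + c(Q)) of the Z charged, an estimate of 47.6%. I expected the flasks to move from the first limit towards the second as they got hotter, dawn nearer the line and noon nearer the free-G share. I committed to J plus D close to that share in noon and below it in the cooler flasks, and I left the split between J and D open, and with it the order of noon and winter. The thing to watch is J plus D against that share.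

The forecast put noon first, saying “Noon should still be highest”, with 34% there, 22% in winter, 7% in dawn and 1.5% in autumn. Its noon value stood under my free-G share, but it named an order where I had left one open.

The flasks gave the most J in winter, 29.0%, then 17.9% in noon, 12.4% in dawn and 2.41% in autumn.

    Z + G → J (k = 1.35 L mol⁻¹ s⁻¹, Ea = 42.0 kJ mol⁻¹)
    G + Q → L (k = 1.03 L mol⁻¹ s⁻¹, Ea = 51.0 kJ mol⁻¹)
    J + L → D (k = 4.40 L mol⁻¹ s⁻¹, Ea = 43.0 kJ mol⁻¹)
    G + X → E (k = 24.2 L mol⁻¹ s⁻¹, Ea = 39.0 kJ mol⁻¹)
    (constants at 50 °C)

In noon, 49.8% of the Z had converted, 2.2 percentage points above the free-G share of 47.6%, so that share is an estimate and no bound; G stood at 4.43% of its charge, and the Z converted stood as 31.9% D beside 17.9% J. That J in noon rests in part on two things acting together, the depletion of X and the hour of the reading: with X held, noon read 9.67%, and read at 30.0 min it stood at 4.96%. With 30 mM of G in the winter recipe the free-G share reads 133%, above the charge of Z, so I expected G not to stop that flask; at 3.0 min it held 49.9% of its G, with 48.6% J and 24.0% D.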